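The route rests on cutting ring C at the O1–C8a bond. The feature exploited is that O1 bridges the aromatic carbon C8a of ring A and the benzylic stereocentre C2 that carries ring B. O1 can therefore be brought in as the C2 hydroxyl of an open-chain anti diol and joined to C8a at an aryl triflate flanked by the C8 prenyl group. One palladium-catalysed intramolecular O-arylation closes the pyran without breaking the C2–O or C3–O bonds, so the 2R,3S (trans) pattern is carried over intact. The precursor is the (1R,2S)-1,3-diarylpropane-1,2-diol, MOM-protected at the C3 oxygen and on all phenols, built by auxiliary-controlled glycolate alkylation and chelation-controlled ketone reduction.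

Key step: step 16

Remark: 2,4,6-trihydroxybenzaldehyde (the formylation product of phloroglucinol) and methyl glycolate are taken as purchased, and flavan numbering (O1, C2, C3, C4, C4a, C5 to C8, C8a) is also used for the open-chain compounds.

Step 1
Reactants: 1 2,4,6-trihydroxybenzaldehyde
Product: 2 2-hydroxy-4,6-bis(methoxymethoxy)benzaldehyde
Conditions: MOMCl (2.2 equiv), i-Pr2NEt, CH2Cl2, 0 °C → rt
Reagents that add atoms: chloromethyl methyl ether (MOMCl), COCCl
Why: Williamson-type O-alkylation (MOM protection) in which the acidic 4-OH and one of the two equivalent ortho hydroxyls react while the last ortho hydroxyl is held back by its hydrogen bond to the formyl oxygen.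

Step 2
Reactants: 3 2-methylbut-3-en-2-ol
Product: 5 methyl 2-methylbut-3-en-2-yl carbonate, via lithium 2-methylbut-3-en-2-olate 4 (not isolated)
Conditions: n-BuLi, THF, −78 °C; then ClCO2Me, −78 °C → rt
Reagents that add atoms: methyl chloroformate, COC(=O)Cl
Why: O-acylation of a pre-formed tertiary lithium alkoxide by a chloroformate (carbonate formation), the deprotonation being needed because a tertiary allylic alcohol is too hindered for amine-base acylation.

Step 3
Reactants: 2 2-hydroxy-4,6-bis(methoxymethoxy)benzaldehyde; 5 methyl 2-methylbut-3-en-2-yl carbonate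
Product: 6 2,4-bis(methoxymethoxy)-6-[(2-methylbut-3-en-2-yl)oxy]benzaldehyde
Conditions: Pd(PPh3)4 (2 mol%), THF, 0 °C, stopped as soon as 2 is consumed
Reagents that add atoms: none
Why: Tsuji–Trost O-allylation in which zerovalent palladium ionises the tertiary carbonate with loss of CO2, the methoxide released deprotonates the phenol, and the phenoxide attacks the more substituted terminus of the 1,1-dimethylallyl palladium cation under kinetic control at low temperature to give the tertiary aryl ether.

Step 4
Reactants: 6 2,4-bis(methoxymethoxy)-6-[(2-methylbut-3-en-2-yl)oxy]benzaldehyde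
Product: 8 2-hydroxy-4,6-bis(methoxymethoxy)-3-(3-methylbut-2-en-1-yl)benzaldehyde, via ortho-dienone Claisen intermediate 7 (not isolated)
Conditions: PhMe, 110 °C, sealed tube
Reagents that add atoms: none
Why: Aromatic Claisen rearrangement, a [3,3]-sigmatropic shift that can deliver the allyl unit, with its termini transposed, only to the single free ortho carbon, so the 3-methylbut-2-enyl group ends next to the phenol that is regenerated when dienone 7 tautomerises.

Step 5
Reactants: 8 2-hydroxy-4,6-bis(methoxymethoxy)-3-(3-methylbut-2-en-1-yl)benzaldehyde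
Product: 9 2-formyl-3,5-bis(methoxymethoxy)-6-(3-methylbut-2-en-1-yl)phenyl trifluoromethanesulfonate
Conditions: PhNTf2, Cs2CO3, DMF, rt
Reagents that add atoms: N-phenylbis(trifluoromethanesulfonimide) (PhNTf2), O=S(=O)(N(c1ccccc1)S(=O)(=O)C(F)(F)F)C(F)(F)F
Why: O-sulfonylation (triflation) of the cesium phenoxide by a mild triflyl donor under purely basic conditions, which excludes acid-induced cyclisation of the ortho prenyl group onto the phenol and leaves the MOM ethers untouched.

Step 6
Reactants: 9 2-formyl-3,5-bis(methoxymethoxy)-6-(3-methylbut-2-en-1-yl)phenyl trifluoromethanesulfonate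
Product: 10 2-(hydroxymethyl)-3,5-bis(methoxymethoxy)-6-(3-methylbut-2-en-1-yl)phenyl trifluoromethanesulfonate
Conditions: NaBH4, MeOH/THF, 0 °C
Reagents that add atoms: none
Why: Borohydride reduction of an aryl aldehyde, to which the aryl triflate, the MOM acetals and the trisubstituted alkene are inert at 0 °C.

Step 7
Reactants: 10 2-(hydroxymethyl)-3,5-bis(methoxymethoxy)-6-(3-methylbut-2-en-1-yl)phenyl trifluoromethanesulfonate
Product: 11 2-(bromomethyl)-3,5-bis(methoxymethoxy)-6-(3-methylbut-2-en-1-yl)phenyl trifluoromethanesulfonate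
Conditions: CBr4, PPh3, CH2Cl2, 0 °C; used at once
Reagents that add atoms: carbon tetrabromide, BrC(Br)(Br)Br
Why: Appel bromination, a neutral SN2 displacement of the oxyphosphonium ion of a primary benzylic alcohol by bromide that spares acetals, alkene and triflate, while the ortho triflate inductively tempers ionisation of the electron-rich benzylic bromide.

Step 8
Reactants: 12 methyl glycolate
Product: 13 methyl 2-(methoxymethoxy)acetate
Conditions: MOMCl, i-Pr2NEt, CH2Cl2, 0 °C → rt
Reagents that add atoms: chloromethyl methyl ether (MOMCl), COCCl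
Why: MOM protection of a primary alcohol by alkylation with an α-chloro ether in the presence of a hindered amine base.

Step 9
Reactants: 13 methyl 2-(methoxymethoxy)acetate
Product: 14 2-(methoxymethoxy)acetic acid
Conditions: LiOH, THF/H2O, 0 °C → rt; then 1 M HCl to pH 3 at 0 °C, extraction
Reagents that add atoms: lithium hydroxide, [Li+].[OH-]
Why: Saponification of a methyl ester, the MOM acetal being stable to base and to the brief cold acidification.

Step 10
Reactants: 14 2-(methoxymethoxy)acetic acid; 15 (R)-4-benzyl-2-oxazolidinone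
Product: 17 (R)-4-benzyl-3-[2-(methoxymethoxy)acetyl]oxazolidin-2-one, via mixed pivalic anhydride 16 (not isolated)
Conditions: PivCl, Et3N, THF, −20 °C; then 15, LiCl, −20 °C → rt
Reagents that add atoms: none
Why: N-acylation of the oxazolidinone through a mixed anhydride whose hindered pivaloyl carbonyl directs attack to the glycolyl carbonyl, a method that avoids an acid chloride and the HCl that would endanger the acetal.

Step 11
Reactants: 17 (R)-4-benzyl-3-[2-(methoxymethoxy)acetyl]oxazolidin-2-one; 11 2-(bromomethyl)-3,5-bis(methoxymethoxy)-6-(3-methylbut-2-en-1-yl)phenyl trifluoromethanesulfonate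
Product: 19 (R)-4-benzyl-3-[(S)-2-(methoxymethoxy)-3-{2,4-bis(methoxymethoxy)-5-(3-methylbut-2-en-1-yl)-6-[(trifluoromethylsulfonyl)oxy]phenyl}propanoyl]oxazolidin-2-one, via sodium Z-enolate 18 (not isolated)
Conditions: 17 (1.5 equiv), NaN(SiMe3)2 (1.4 equiv), THF, −78 °C; then 11 (1.0 equiv), −78 → −45 °C
Reagents that add atoms: none
Why: Evans asymmetric alkylation in which the sodium Z-enolate is chelated to the oxazolidinone carbonyl, the (R)-benzyl group screens one face and the reactive benzylic bromide enters from the other, which sets C3 as S.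

Step 12
Reactants: 19 (R)-4-benzyl-3-[(S)-2-(methoxymethoxy)-3-{2,4-bis(methoxymethoxy)-5-(3-methylbut-2-en-1-yl)-6-[(trifluoromethylsulfonyl)oxy]phenyl}propanoyl]oxazolidin-2-one
Product: 20 (S)-N-methoxy-2-(methoxymethoxy)-N-methyl-3-{2,4-bis(methoxymethoxy)-5-(3-methylbut-2-en-1-yl)-6-[(trifluoromethylsulfonyl)oxy]phenyl}propanamide
Conditions: MeNHOMe·HCl, AlMe3, CH2Cl2, −10 → 0 °C; aqueous potassium sodium tartrate
Reagents that add atoms: N,O-dimethylhydroxylamine hydrochloride, CNOC.Cl
Why: Weinreb transamidation in which the aluminium amide attacks the exocyclic imide carbonyl, activated by the α-alkoxy group, and releases the auxiliary without enolisation, so C3 is untouched.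

Step 13
Reactants: 21 4-bromobenzene-1,2-diol
Product: 22 4-bromo-1,2-bis(methoxymethoxy)benzene
Conditions: MOMCl (2.5 equiv), i-Pr2NEt, CH2Cl2, 0 °C → rt
Reagents that add atoms: chloromethyl methyl ether (MOMCl), COCCl
Why: Twofold MOM protection of a catechol by O-alkylation with an α-chloro ether and a hindered amine base.

Step 14
Reactants: 20 (S)-N-methoxy-2-(methoxymethoxy)-N-methyl-3-{2,4-bis(methoxymethoxy)-5-(3-methylbut-2-en-1-yl)-6-[(trifluoromethylsulfonyl)oxy]phenyl}propanamide; 22 4-bromo-1,2-bis(methoxymethoxy)benzene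
Product: 24 (S)-1-[3,4-bis(methoxymethoxy)phenyl]-2-(methoxymethoxy)-3-{2,4-bis(methoxymethoxy)-5-(3-methylbut-2-en-1-yl)-6-[(trifluoromethylsulfonyl)oxy]phenyl}propan-1-one, via arylmagnesium bromide 23 (not isolated)
Conditions: 22, Mg, THF, 40 °C; then 20, THF, −20 → 0 °C; aqueous NH4Cl
Reagents that add atoms: none
Why: Weinreb ketone synthesis in which the aryl Grignard reagent adds once to give a magnesium-chelated tetrahedral adduct that collapses only on work-up, so over-addition and enolisation at C3 are avoided, and the aryl triflate does not react with a Grignard reagent in the absence of a transition-metal catalyst.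

Step 15
Reactants: 24 (S)-1-[3,4-bis(methoxymethoxy)phenyl]-2-(methoxymethoxy)-3-{2,4-bis(methoxymethoxy)-5-(3-methylbut-2-en-1-yl)-6-[(trifluoromethylsulfonyl)oxy]phenyl}propan-1-one
Product: 25 (1R,2S)-1-[3,4-bis(methoxymethoxy)phenyl]-2-(methoxymethoxy)-3-{2,4-bis(methoxymethoxy)-5-(3-methylbut-2-en-1-yl)-6-[(trifluoromethylsulfonyl)oxy]phenyl}propan-1-ol
Conditions: Zn(BH4)2, Et2O, −30 → 0 °C
Reagents that add atoms: none
Why: Chelation-controlled (Cram chelate) ketone reduction in which zinc bridges the carbonyl oxygen and the α-MOM ether oxygen and hydride arrives on the chelate face away from the C4 benzyl substituent, which sets C2 as R and gives the anti alcohol.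

Step 16
Reactants: 25 (1R,2S)-1-[3,4-bis(methoxymethoxy)phenyl]-2-(methoxymethoxy)-3-{2,4-bis(methoxymethoxy)-5-(3-methylbut-2-en-1-yl)-6-[(trifluoromethylsulfonyl)oxy]phenyl}propan-1-ol
Product: 26 (2R,3S)-2-[3,4-bis(methoxymethoxy)phenyl]-3,5,7-tris(methoxymethoxy)-8-(3-methylbut-2-en-1-yl)chromane
Conditions: Pd(OAc)2 (5 mol%), rac-2-(di-tert-butylphosphino)-1,1'-binaphthyl (7.5 mol%), anhydrous K3PO4 (2 equiv), PhMe, 80 °C
Reagents that add atoms: none
Why: Pd(OAc)2 is reduced in the flask by the phosphine to zerovalent palladium, which inserts into the C8a–OTf bond; the phosphate base then exchanges triflate on the divalent arylpalladium for the C2 alkoxide to give a seven-membered oxapalladacycle, and C–O reductive elimination forges O1–C8a and returns the catalyst. The closest known reaction type is the palladium-catalysed intramolecular etherification of aryl halides and sulfonates with secondary alcohols (Buchwald–Hartwig-type C–O coupling), which turns 3-(2-halophenyl)propan-1-ols into chromans. Ring C closes as a six-membered ring by formal 6-exo attack of the C2 oxygen on the aromatic carbon C8a, realised as contraction of the palladacycle on reductive elimination. No stereocentre is created: C2 and C3 keep their configurations because neither the C2–O nor the C3–O bond is broken and no benzylic cation forms, so the anti open-chain relationship becomes the 2,3-trans ring relationship. The step needs reductive elimination to outrun β-hydride elimination from the benzylic alkoxide, which the bulky electron-rich di-tert-butylphosphine secures, and it needs six- over five-membered closure, which the MOM cap on the C3 oxygen secures; the mild insoluble phosphate limits S–O cleavage of the triflate, and Heck insertion of the C8 prenyl alkene would require a 4-exo or 5-endo closure and should not compete.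

Step 17
Reactants: 26 (2R,3S)-2-[3,4-bis(methoxymethoxy)phenyl]-3,5,7-tris(methoxymethoxy)-8-(3-methylbut-2-en-1-yl)chromane
Product: 27 8-prenylcatechin
Conditions: concentrated aqueous HCl (to about 0.5 M), degassed MeOH, 40 °C, under argon
Reagents that add atoms: none
Why: Acid-catalysed transacetalisation of the five MOM ethers to methanol (acetal solvolysis, giving volatile dimethoxymethane), run dilute and at mild temperature because protonation of the prenyl alkene, which would lead to chroman formation with the C7 hydroxyl, and ionisation of the benzylic C2–O1 bond are slower than acetal cleavage.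

Compound list
1 | 2,4,6-trihydroxybenzaldehyde | O=Cc1c(O)cc(O)cc1O | starting material
2 | 2-hydroxy-4,6-bis(methoxymethoxy)benzaldehyde | O=Cc1c(O)cc(OCOC)cc1OCOC | intermediate
3 | 2-methylbut-3-en-2-ol | CC(C)(O)C=C | starting material
4 | lithium 2-methylbut-3-en-2-olate | CC(C)([O-])C=C.[Li+] | intermediate
5 | methyl 2-methylbut-3-en-2-yl carbonate | COC(=O)OC(C)(C)C=C | intermediate
6 | 2,4-bis(methoxymethoxy)-6-[(2-methylbut-3-en-2-yl)oxy]benzaldehyde | O=Cc1c(OC(C)(C)C=C)cc(OCOC)cc1OCOC | intermediate
7 | 2,4-bis(methoxymethoxy)-5-(3-methylbut-2-en-1-yl)-6-oxocyclohexa-1,3-diene-1-carbaldehyde (ortho-dienone, racemic at C5) | O=CC1=C(OCOC)C=C(OCOC)C(CC=C(C)C)C1=O | intermediate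
8 | 2-hydroxy-4,6-bis(methoxymethoxy)-3-(3-methylbut-2-en-1-yl)benzaldehyde | O=Cc1c(O)c(CC=C(C)C)c(OCOC)cc1OCOC | intermediate
9 | 2-formyl-3,5-bis(methoxymethoxy)-6-(3-methylbut-2-en-1-yl)phenyl trifluoromethanesulfonate | O=Cc1c(OS(=O)(=O)C(F)(F)F)c(CC=C(C)C)c(OCOC)cc1OCOC | intermediate
10 | 2-(hydroxymethyl)-3,5-bis(methoxymethoxy)-6-(3-methylbut-2-en-1-yl)phenyl trifluoromethanesulfonate | OCc1c(OS(=O)(=O)C(F)(F)F)c(CC=C(C)C)c(OCOC)cc1OCOC | intermediate
11 | 2-(bromomethyl)-3,5-bis(methoxymethoxy)-6-(3-methylbut-2-en-1-yl)phenyl trifluoromethanesulfonate | BrCc1c(OS(=O)(=O)C(F)(F)F)c(CC=C(C)C)c(OCOC)cc1OCOC | intermediate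
12 | methyl glycolate | COC(=O)CO | starting material
13 | methyl 2-(methoxymethoxy)acetate | COCOCC(=O)OC | intermediate
14 | 2-(methoxymethoxy)acetic acid | COCOCC(=O)O | intermediate
15 | (R)-4-benzyl-2-oxazolidinone | O=C1N[C@H](Cc2ccccc2)CO1 | starting material
16 | 2-(methoxymethoxy)acetic pivalic anhydride | COCOCC(=O)OC(=O)C(C)(C)C | intermediate
17 | (R)-4-benzyl-3-[2-(methoxymethoxy)acetyl]oxazolidin-2-one | COCOCC(=O)N1[C@H](Cc2ccccc2)COC1=O | intermediate
18 | sodium Z-enolate of 17 (MOM-oxy group cis to the enolate oxygen) | COCO/C=C(\[O-])N1[C@H](Cc2ccccc2)COC1=O.[Na+] | intermediate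
19 | (R)-4-benzyl-3-[(S)-2-(methoxymethoxy)-3-{2,4-bis(methoxymethoxy)-5-(3-methylbut-2-en-1-yl)-6-[(trifluoromethylsulfonyl)oxy]phenyl}propanoyl]oxazolidin-2-one | CC(C)=CCc1c(OCOC)cc(OCOC)c(C[C@H](OCOC)C(=O)N2[C@H](Cc3ccccc3)COC2=O)c1OS(=O)(=O)C(F)(F)F | intermediate
20 | (S)-N-methoxy-2-(methoxymethoxy)-N-methyl-3-{2,4-bis(methoxymethoxy)-5-(3-methylbut-2-en-1-yl)-6-[(trifluoromethylsulfonyl)oxy]phenyl}propanamide | CC(C)=CCc1c(OCOC)cc(OCOC)c(C[C@H](OCOC)C(=O)N(C)OC)c1OS(=O)(=O)C(F)(F)F | intermediate
21 | 4-bromobenzene-1,2-diol | Oc1ccc(Br)cc1O | starting material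
22 | 4-bromo-1,2-bis(methoxymethoxy)benzene | COCOc1ccc(Br)cc1OCOC | intermediate
23 | [3,4-bis(methoxymethoxy)phenyl]magnesium bromide | COCOc1ccc([Mg]Br)cc1OCOC | intermediate
24 | (S)-1-[3,4-bis(methoxymethoxy)phenyl]-2-(methoxymethoxy)-3-{2,4-bis(methoxymethoxy)-5-(3-methylbut-2-en-1-yl)-6-[(trifluoromethylsulfonyl)oxy]phenyl}propan-1-one | CC(C)=CCc1c(OCOC)cc(OCOC)c(C[C@H](OCOC)C(=O)c2ccc(OCOC)c(OCOC)c2)c1OS(=O)(=O)C(F)(F)F | intermediate
25 | (1R,2S)-1-[3,4-bis(methoxymethoxy)phenyl]-2-(methoxymethoxy)-3-{2,4-bis(methoxymethoxy)-5-(3-methylbut-2-en-1-yl)-6-[(trifluoromethylsulfonyl)oxy]phenyl}propan-1-ol (anti; key-step precursor) | CC(C)=CCc1c(OCOC)cc(OCOC)c(C[C@H](OCOC)[C@H](O)c2ccc(OCOC)c(OCOC)c2)c1OS(=O)(=O)C(F)(F)F | intermediate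
26 | (2R,3S)-2-[3,4-bis(methoxymethoxy)phenyl]-3,5,7-tris(methoxymethoxy)-8-(3-methylbut-2-en-1-yl)chromane (8-prenylcatechin pentakis-MOM ether) | CC(C)=CCc1c(OCOC)cc(OCOC)c2c1O[C@H](c1ccc(OCOC)c(OCOC)c1)[C@@H](OCOC)C2 | intermediate
27 | 8-prenylcatechin, (2R,3S)-2-(3,4-dihydroxyphenyl)-8-(3-methylbut-2-en-1-yl)chromane-3,5,7-triol | CC(C)=CCc1c(O)cc(O)c2c1O[C@H](c1ccc(O)c(O)c1)[C@@H](O)C2 | target

Total step count: 17 steps.
Longest linear sequence: 12 steps (steps 1, 3 to 7, 11, 12, 14 to 17) from 2,4,6-trihydroxybenzaldehyde.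

Steps most likely to fail

Step 16. The palladium alkoxide may undergo β-hydride elimination, which oxidises C2 to the ketone and reduces C8a–OTf to C8a–H. Oxidative addition at the doubly ortho-substituted triflate may be slow, and the base may cleave the triflate at sulfur. The fallback changes the bond that is formed, from O1–C8a to O1–C2, and sets out from ketone 24. Reduction with KBH(s-Bu)3 in THF at −78 °C under Felkin–Anh (non-chelation) control should give the syn alcohol (1S,2S)-1-[3,4-bis(methoxymethoxy)phenyl]-2-(methoxymethoxy)-3-{2,4-bis(methoxymethoxy)-5-(3-methylbut-2-en-1-yl)-6-[(trifluoromethylsulfonyl)oxy]phenyl}propan-1-ol F1. Aqueous Et4NOH in dioxane at room temperature should then cleave the aryl triflate at sulfur to give the phenol (1S,2S)-1-[3,4-bis(methoxymethoxy)phenyl]-3-[2-hydroxy-4,6-bis(methoxymethoxy)-3-(3-methylbut-2-en-1-yl)phenyl]-2-(methoxymethoxy)propan-1-ol F2. An intramolecular Mitsunobu etherification (PPh3, diisopropyl azodicarboxylate, THF, 0 °C) should close the pyran with inversion at the benzylic carbon and come back to the route at 26. Any leakage through a benzylic cation should also favour the 2,3-trans ring.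

Step 11. The α-alkoxy enolate 18 may decompose before it alkylates the doubly ortho-substituted bromide, and bromide 11 may ionise and self-condense. The fallback replaces the alkylation by an aldol addition followed by deoxygenation and sets out from aldehyde 9 and acid 14. Acid 14 is coupled under the conditions of step 10 with purchased (S)-4-benzyl-2-oxazolidinone to give (S)-4-benzyl-3-[2-(methoxymethoxy)acetyl]oxazolidin-2-one F3; the enantiomeric auxiliary is needed because the boron aldol uses the enolate face opposite to the one used in the chelated alkylation. Its dibutylboron Z-enolate (Bu2BOTf, i-Pr2NEt, CH2Cl2, −78 °C) should add to 9 in an Evans syn-aldol reaction to give the (2S,3R) β-hydroxy imide F4. 1,1'-Thiocarbonyldiimidazole with catalytic DMAP should convert the benzylic hydroxyl into the imidazole-1-carbothioate F5. Barton–McCombie deoxygenation (Bu3SnH, AIBN, PhMe, 90 °C) should remove the benzylic oxygen to give (S)-4-benzyl-3-[(S)-2-(methoxymethoxy)-3-arylpropanoyl]oxazolidin-2-one F6, which carries the same C3 configuration as 19. The conditions of step 12 then cleave the auxiliary, and the fallback comes back to the route at Weinreb amide 20.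

Step 3. The tertiary ether may re-ionise on palladium and isomerise to the linear prenyl ether, because the chelated phenoxide is a good leaving group, or the electron-rich ring may be allylated at carbon. The fallback builds the ether without a π-allyl intermediate and sets out from phenol 2. Copper-catalysed propargylation with purchased 3-chloro-3-methylbut-1-yne (DBU, catalytic CuCl2, MeCN, 0 °C) should give the tertiary propargyl ether 2,4-bis(methoxymethoxy)-6-[(2-methylbut-3-yn-2-yl)oxy]benzaldehyde F7. Semi-hydrogenation (H2, Pd/CaCO3 poisoned with Pb(OAc)2, quinoline, EtOAc, rt) should then reduce the alkyne to the alkene and come back to the route at 6.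

Further compounds
F1 | step 16 | (1S,2S)-1-[3,4-bis(methoxymethoxy)phenyl]-2-(methoxymethoxy)-3-{2,4-bis(methoxymethoxy)-5-(3-methylbut-2-en-1-yl)-6-[(trifluoromethylsulfonyl)oxy]phenyl}propan-1-ol (syn) | CC(C)=CCc1c(OCOC)cc(OCOC)c(C[C@H](OCOC)[C@@H](O)c2ccc(OCOC)c(OCOC)c2)c1OS(=O)(=O)C(F)(F)F
F2 | step 16 | (1S,2S)-1-[3,4-bis(methoxymethoxy)phenyl]-3-[2-hydroxy-4,6-bis(methoxymethoxy)-3-(3-methylbut-2-en-1-yl)phenyl]-2-(methoxymethoxy)propan-1-ol | CC(C)=CCc1c(OCOC)cc(OCOC)c(C[C@H](OCOC)[C@@H](O)c2ccc(OCOC)c(OCOC)c2)c1O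
F3 | step 11 | (S)-4-benzyl-3-[2-(methoxymethoxy)acetyl]oxazolidin-2-one | COCOCC(=O)N1[C@@H](Cc2ccccc2)COC1=O
F4 | step 11 | (S)-4-benzyl-3-[(2S,3R)-3-hydroxy-2-(methoxymethoxy)-3-{2,4-bis(methoxymethoxy)-5-(3-methylbut-2-en-1-yl)-6-[(trifluoromethylsulfonyl)oxy]phenyl}propanoyl]oxazolidin-2-one | CC(C)=CCc1c(OCOC)cc(OCOC)c([C@@H](O)[C@H](OCOC)C(=O)N2[C@@H](Cc3ccccc3)COC2=O)c1OS(=O)(=O)C(F)(F)F
F5 | step 11 | O-benzylic 1H-imidazole-1-carbothioate of F4 | CC(C)=CCc1c(OCOC)cc(OCOC)c([C@@H](OC(=S)n2ccnc2)[C@H](OCOC)C(=O)N2[C@@H](Cc3ccccc3)COC2=O)c1OS(=O)(=O)C(F)(F)F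
F6 | step 11 | (S)-4-benzyl-3-[(S)-2-(methoxymethoxy)-3-{2,4-bis(methoxymethoxy)-5-(3-methylbut-2-en-1-yl)-6-[(trifluoromethylsulfonyl)oxy]phenyl}propanoyl]oxazolidin-2-one | CC(C)=CCc1c(OCOC)cc(OCOC)c(C[C@H](OCOC)C(=O)N2[C@@H](Cc3ccccc3)COC2=O)c1OS(=O)(=O)C(F)(F)F
F7 | step 3 | 2,4-bis(methoxymethoxy)-6-[(2-methylbut-3-yn-2-yl)oxy]benzaldehyde | O=Cc1c(OC(C)(C)C#C)cc(OCOC)cc1OCOC
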